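## Retrosynthetic overview

1. Target: (5R,6S,6'R)-5,6-epoxy-5,6-dihydro-β,ε-carotene. The last bond made is C11=C12, by Wittig reaction of a C25 ylide (ε end) with an epoxy C15 aldehyde, so that no carbanion and no acid ever sits next to the oxirane.
2. The C25 part comes from the C15 phosphonium salt of (R)-α-ionone (ε-ring and C6' bought) and the C10 trienedial. The epoxy C15 aldehyde comes from a C5 nitrile phosphonate and a C10 epoxy aldehyde.
3. Key disconnection: the 7-oxabicyclo[4.1.0]heptane is cut at C5–C6 and C6–O to an acyclic α-chloro ester carrying a methyl ketone (from methyl 3,3-dimethylpent-4-enoate and bromoacetone). One enantioselective intramolecular Darzens annulation closes both rings and sets C5 and C6 together.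
4. Ring order: the ε-ring is present from the start; the cyclohexane ring (C5–C6 aldol bond) and the oxirane ring (O–C6 bond) form together in step 3.

Assumption: (R)-α-ionone is bought as the single enantiomer.
Assumption: the cinchona-derived catalyst of step 3 is chosen from the pseudoenantiomeric pair, by the measured sense, to give the (1S,6R) ester.

## Route

Step 1
Reactants: 1 methyl 3,3-dimethylpent-4-enoate
Product: 2 methyl 2-chloro-3,3-dimethylpent-4-enoate
Conditions: LiN(i-Pr)2, THF, −78 °C; enolate added to N-chlorosuccinimide, THF, −78 °C; 1 M HCl quench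
Reagents that add atoms: N-chlorosuccinimide, O=C1CCC(=O)N1Cl
Why: Electrophilic α-chlorination of a lithium ester enolate (inverse addition limits dichlorination); the C–Cl centre is left racemic on purpose because it is planarised again in step 3.

Step 2
Reactants: 2 methyl 2-chloro-3,3-dimethylpent-4-enoate; 3 bromoacetone
Product: 5 methyl 2-chloro-3,3-dimethyl-7-oxooctanoate, via alkylborane 4 (not isolated)
Conditions: 9-borabicyclo[3.3.1]nonane, THF, 0 °C → rt; then 3 and potassium 2,6-di-tert-butylphenoxide, THF, 0 °C; aqueous work-up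
Reagents that add atoms: none
Why: Anti-Markovnikov hydroboration puts boron on the terminal carbon, and Brown's α-alkylation of bromoacetone with a B-alkyl-9-borabicyclononane (ate complex, 1,2-alkyl shift with loss of bromide, protonolysis of the boron enolate) adds the three-carbon methyl ketone unit, the weak hindered phenoxide leaving the α-chloro ester alone.

Step 3
Reactants: 5 methyl 2-chloro-3,3-dimethyl-7-oxooctanoate
Product: 7 methyl (1S,6R)-2,2,6-trimethyl-7-oxabicyclo[4.1.0]heptane-1-carboxylate, via trans-chlorohydrin 6 (not isolated)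
Conditions: N-(9-anthracenylmethyl)cinchoninium or N-(9-anthracenylmethyl)cinchonidinium chloride (10 mol%; the pseudoenantiomer that gives the drawn configuration), CsOH·H2O (solid), toluene–CH2Cl2, 0.02 M, −40 → −20 °C
Reagents that add atoms: none
Why: Proposed new method: an intramolecular Darzens annulation (aldol, then 3-exo-tet SN2) under chiral phase-transfer catalysis, in which the α-chloro ester enolate, ion-paired with the cinchona-derived cation, adds reversibly to the methyl ketone to close the cyclohexane ring (6-enolexo aldol), only the adduct with O− anti to C–Cl can expel chloride to close the oxirane, and this irreversible closure inside the chiral ion pair fixes C5 and C6 together (cis fusion is forced by the ring, so control of one enolate face sets both centres); the closest known reactions are the base-mediated Darzens condensation of α-chloro esters with ketones and the cinchona phase-transfer Darzens reaction of α-chloro ketones with aldehydes.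

Step 4
Reactants: 7 methyl (1S,6R)-2,2,6-trimethyl-7-oxabicyclo[4.1.0]heptane-1-carboxylate
Product: 8 (1S,6R)-2,2,6-trimethyl-7-oxabicyclo[4.1.0]heptane-1-carbaldehyde
Conditions: i-Bu2AlH (1.1 equiv), CH2Cl2, −78 °C; MeOH, then aq. potassium sodium tartrate
Reagents that add atoms: none
Why: Partial ester reduction by i-Bu2AlH, whose aluminium hemiacetal of this hindered ester survives at −78 °C and gives the aldehyde only on work-up; the aldehyde has no α-hydrogen, so neither stereocentre can epimerise.

Step 5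
Reactants: 8 (1S,6R)-2,2,6-trimethyl-7-oxabicyclo[4.1.0]heptane-1-carbaldehyde; 9 diethyl [(2E)-3-cyano-2-methylprop-2-en-1-yl]phosphonate
Product: 10 (2E,4E)-3-methyl-5-[(1S,6R)-2,2,6-trimethyl-7-oxabicyclo[4.1.0]heptan-1-yl]penta-2,4-dienenitrile
Conditions: NaH, THF, 0 °C; then 8, 0 °C → rt; (2Z) isomer removed on Et3N-deactivated silica
Reagents that add atoms: none
Why: Vinylogous Horner–Wadsworth–Emmons olefination, in which the small stabilised phosphonate anion reaches the hindered, non-enolisable aldehyde and forms C7=C8 as the E alkene while the basic medium leaves the oxirane untouched.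

Step 6
Reactants: 10 (2E,4E)-3-methyl-5-[(1S,6R)-2,2,6-trimethyl-7-oxabicyclo[4.1.0]heptan-1-yl]penta-2,4-dienenitrile
Product: 11 (2E,4E)-3-methyl-5-[(1S,6R)-2,2,6-trimethyl-7-oxabicyclo[4.1.0]heptan-1-yl]penta-2,4-dienal
Conditions: i-Bu2AlH (1.2 equiv), toluene, −78 °C; then H2O, pH 5 potassium sodium tartrate buffer, 0 °C
Reagents that add atoms: water, O
Why: Partial reduction of the conjugated nitrile to the N-aluminio aldimine, then buffered hydrolysis in which water supplies the carbonyl oxygen and nitrogen leaves as ammonia (the standard retinoid nitrile-to-aldehyde reduction); the mild buffer keeps strong acid away from the vinyl oxirane.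

Step 7
Reactants: 12 (R)-α-ionone
Product: 13 (1E)-3-methyl-1-[(1R)-2,6,6-trimethylcyclohex-2-en-1-yl]penta-1,4-dien-3-ol
Conditions: CH2=CHMgBr, THF, −20 → 0 °C; water work-up
Reagents that add atoms: vinylmagnesium bromide, C=C[Mg]Br
Why: 1,2-Grignard addition to the enone carbonyl; the carbinol centre forms as both epimers, which does not matter because it is ionised in step 8, and the ring stereocentre is not touched.

Step 8
Reactants: 13 (1E)-3-methyl-1-[(1R)-2,6,6-trimethylcyclohex-2-en-1-yl]penta-1,4-dien-3-ol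
Product: 14 [(2E,4E)-3-methyl-5-[(1R)-2,6,6-trimethylcyclohex-2-en-1-yl]penta-2,4-dien-1-yl]triphenylphosphonium bromide
Conditions: Ph3P·HBr, MeOH, rt; crystallisation
Reagents that add atoms: triphenylphosphine hydrobromide, [Br-].c1ccc(cc1)[PH+](c1ccccc1)c1ccccc1
Why: SN1-type allylic transposition in which the tertiary allylic alcohol ionises and PPh3 captures the pentadienyl cation at its primary terminus, the standard C15 Wittig salt synthesis, which is expected to keep the ε-ring double bond and the ring stereocentre in place.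

Step 9
Reactants: 14 [(2E,4E)-3-methyl-5-[(1R)-2,6,6-trimethylcyclohex-2-en-1-yl]penta-2,4-dien-1-yl]triphenylphosphonium bromide; 15 (2E,4E,6E)-2,7-dimethylocta-2,4,6-trienedial
Product: 16 (2E,4E,6E,8E,10E,12E)-2,7,11-trimethyl-13-[(1R)-2,6,6-trimethylcyclohex-2-en-1-yl]trideca-2,4,6,8,10,12-hexaenal
Conditions: 15 (2.5 equiv), NaOMe, MeOH–CH2Cl2, −10 °C → rt; then heptane, 80 °C; excess 15 recovered
Reagents that add atoms: none
Why: Wittig mono-olefination of the symmetrical dialdehyde, used in excess so that only one aldehyde reacts, followed by thermal equilibration of the new C11'=C12' bond to E.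

Step 10
Reactants: 16 (2E,4E,6E,8E,10E,12E)-2,7,11-trimethyl-13-[(1R)-2,6,6-trimethylcyclohex-2-en-1-yl]trideca-2,4,6,8,10,12-hexaenal
Product: 17 (2E,4E,6E,8E,10E,12E)-2,7,11-trimethyl-13-[(1R)-2,6,6-trimethylcyclohex-2-en-1-yl]trideca-2,4,6,8,10,12-hexaen-1-ol
Conditions: NaBH4, EtOH–THF, 0 °C
Reagents that add atoms: none
Why: 1,2-Hydride reduction of the conjugated aldehyde to the allylic alcohol; no stereocentre is formed.

Step 11
Reactants: 17 (2E,4E,6E,8E,10E,12E)-2,7,11-trimethyl-13-[(1R)-2,6,6-trimethylcyclohex-2-en-1-yl]trideca-2,4,6,8,10,12-hexaen-1-ol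
Product: 18 [(2E,4E,6E,8E,10E,12E)-2,7,11-trimethyl-13-[(1R)-2,6,6-trimethylcyclohex-2-en-1-yl]trideca-2,4,6,8,10,12-hexaen-1-yl]triphenylphosphonium bromide
Conditions: Ph3P·HBr, MeOH–CH2Cl2, rt, dark
Reagents that add atoms: triphenylphosphine hydrobromide, [Br-].c1ccc(cc1)[PH+](c1ccccc1)c1ccccc1
Why: Ionisation of the polyenyl allylic alcohol and capture by PPh3 at the primary carbon, as in the retinol to retinylphosphonium conversion; no oxirane is present yet, so the acid does no harm.

Step 12
Reactants: 18 [(2E,4E,6E,8E,10E,12E)-2,7,11-trimethyl-13-[(1R)-2,6,6-trimethylcyclohex-2-en-1-yl]trideca-2,4,6,8,10,12-hexaen-1-yl]triphenylphosphonium bromide; 11 (2E,4E)-3-methyl-5-[(1S,6R)-2,2,6-trimethyl-7-oxabicyclo[4.1.0]heptan-1-yl]penta-2,4-dienal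
Product: 19 (5R,6S,6'R)-5,6-epoxy-5,6-dihydro-β,ε-carotene
Conditions: 18 (1.1 equiv), NaOMe, MeOH–CH2Cl2, 0 °C → rt, dark, argon; then heptane, 80 °C; crystallisation from CH2Cl2–MeOH with 0.1% Et3N
Reagents that add atoms: none
Why: Wittig reaction of the C25 ylide with the epoxy C15 aldehyde forms C11=C12 under basic conditions that the oxirane tolerates, and thermal equilibration gives the all-E polyene without touching C5, C6 or C6'.

## Compound list

1 | methyl 3,3-dimethylpent-4-enoate | COC(=O)CC(C)(C)C=C | starting material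
2 | methyl 2-chloro-3,3-dimethylpent-4-enoate (racemic) | COC(=O)C(Cl)C(C)(C)C=C | intermediate
3 | bromoacetone (1-bromopropan-2-one) | CC(=O)CBr | starting material
4 | methyl 5-(9-borabicyclo[3.3.1]nonan-9-yl)-2-chloro-3,3-dimethylpentanoate (racemic; not isolated) | COC(=O)C(Cl)C(C)(C)CCB1C2CCCC1CCC2 | intermediate
5 | methyl 2-chloro-3,3-dimethyl-7-oxooctanoate (racemic) | COC(=O)C(Cl)C(C)(C)CCCC(C)=O | intermediate
6 | methyl (1R,2R)-1-chloro-2-hydroxy-2,6,6-trimethylcyclohexane-1-carboxylate (trans-chlorohydrin, present as its alkoxide; not isolated) | COC(=O)[C@@]1(Cl)C(C)(C)CCC[C@@]1(C)O | intermediate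
7 | methyl (1S,6R)-2,2,6-trimethyl-7-oxabicyclo[4.1.0]heptane-1-carboxylate | COC(=O)[C@@]12O[C@]1(C)CCCC2(C)C | intermediate
8 | (1S,6R)-2,2,6-trimethyl-7-oxabicyclo[4.1.0]heptane-1-carbaldehyde | O=C[C@@]12O[C@]1(C)CCCC2(C)C | intermediate
9 | diethyl [(2E)-3-cyano-2-methylprop-2-en-1-yl]phosphonate | CCOP(=O)(C/C(C)=C/C#N)OCC | starting material
10 | (2E,4E)-3-methyl-5-[(1S,6R)-2,2,6-trimethyl-7-oxabicyclo[4.1.0]heptan-1-yl]penta-2,4-dienenitrile | N#C/C=C(C)/C=C/[C@@]12O[C@]1(C)CCCC2(C)C | intermediate
11 | (2E,4E)-3-methyl-5-[(1S,6R)-2,2,6-trimethyl-7-oxabicyclo[4.1.0]heptan-1-yl]penta-2,4-dienal | O=C/C=C(C)/C=C/[C@@]12O[C@]1(C)CCCC2(C)C | intermediate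
12 | (R)-α-ionone, (3E)-4-[(1R)-2,6,6-trimethylcyclohex-2-en-1-yl]but-3-en-2-one | CC1=CCCC(C)(C)[C@H]1/C=C/C(C)=O | starting material
13 | (1E)-3-methyl-1-[(1R)-2,6,6-trimethylcyclohex-2-en-1-yl]penta-1,4-dien-3-ol (both C3 epimers) | CC1=CCCC(C)(C)[C@H]1/C=C/C(C)(O)C=C | intermediate
14 | [(2E,4E)-3-methyl-5-[(1R)-2,6,6-trimethylcyclohex-2-en-1-yl]penta-2,4-dien-1-yl]triphenylphosphonium bromide | [Br-].CC1=CCCC(C)(C)[C@H]1/C=C/C(C)=C/C[P+](c1ccccc1)(c1ccccc1)c1ccccc1 | intermediate
15 | (2E,4E,6E)-2,7-dimethylocta-2,4,6-trienedial | O=C/C(C)=C/C=C/C=C(C)/C=O | starting material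
16 | (2E,4E,6E,8E,10E,12E)-2,7,11-trimethyl-13-[(1R)-2,6,6-trimethylcyclohex-2-en-1-yl]trideca-2,4,6,8,10,12-hexaenal | CC1=CCCC(C)(C)[C@H]1/C=C/C(C)=C/C=C/C(C)=C/C=C/C=C(C)/C=O | intermediate
17 | (2E,4E,6E,8E,10E,12E)-2,7,11-trimethyl-13-[(1R)-2,6,6-trimethylcyclohex-2-en-1-yl]trideca-2,4,6,8,10,12-hexaen-1-ol | CC1=CCCC(C)(C)[C@H]1/C=C/C(C)=C/C=C/C(C)=C/C=C/C=C(C)/CO | intermediate
18 | [(2E,4E,6E,8E,10E,12E)-2,7,11-trimethyl-13-[(1R)-2,6,6-trimethylcyclohex-2-en-1-yl]trideca-2,4,6,8,10,12-hexaen-1-yl]triphenylphosphonium bromide | [Br-].CC1=CCCC(C)(C)[C@H]1/C=C/C(C)=C/C=C/C(C)=C/C=C/C=C(C)/C[P+](c1ccccc1)(c1ccccc1)c1ccccc1 | intermediate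
19 | (5R,6S,6'R)-5,6-epoxy-5,6-dihydro-β,ε-carotene | CC1=CCCC(C)(C)[C@H]1/C=C/C(C)=C/C=C/C(C)=C/C=C/C=C(C)/C=C/C=C(C)/C=C/[C@@]12O[C@]1(C)CCCC2(C)C | target

## Step count and weak points

Total: 12 steps. Longest linear sequence: 7 steps (steps 1 to 6, then step 12).

Step 3 is the most likely to fail: it is a new enantioselective annulation, the enantiomeric excess cannot be predicted, and Claisen condensation of the ketone enolate onto the ester competes. The fallback sets out from 5 and comes back to the route at 8. It moves stereocontrol from the catalyst to a covalent auxiliary whose diastereomeric products can be separated. Acid hydrolysis of 5 (6 M HCl, 1,4-dioxane, 80 °C; no base, so no premature cyclisation) gives 2-chloro-3,3-dimethyl-7-oxooctanoic acid F1. Esterification with the 8-phenylmenthol enantiomer that leads to the (1S,6R) oxirane (N,N'-dicyclohexylcarbodiimide, 4-(dimethylamino)pyridine, CH2Cl2) gives 8-phenylmenthyl 2-chloro-3,3-dimethyl-7-oxooctanoate F2. KOt-Bu (CH2Cl2, −78 → −20 °C) then closes both rings, the bulky ester also blocking the Claisen path. The (1S,6R) diastereomer, 8-phenylmenthyl (1S,6R)-2,2,6-trimethyl-7-oxabicyclo[4.1.0]heptane-1-carboxylate F3, is separated from its (1R,6S) epimer by chromatography or crystallisation. LiAlH4 (Et2O, 0 °C) releases the auxiliary and gives [(1R,6R)-2,2,6-trimethyl-7-oxabicyclo[4.1.0]heptan-1-yl]methanol F4, which Dess–Martin periodinane (NaHCO3, CH2Cl2) oxidises to 8.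

Step 2 is second: the α-chloro ester may not survive the boron alkylation, or alkyl transfer from boron may be poor. The fallback sets out from 2 and comes back at 5. It replaces the boron chemistry by a radical chain. Iodine-atom-transfer addition of iodoacetone to the terminal alkene (Et3B 0.2 equiv, air, CH2Cl2, rt) gives methyl 2-chloro-4-iodo-3,3-dimethyl-7-oxooctanoate F5 as a diastereomer mixture. n-Bu3SnH (1.05 equiv, 2,2'-azobis(2-methylpropionitrile), toluene, 80 °C) then removes the iodine, far faster than it attacks the C–Cl bond, and gives 5.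

Step 4 is third: the hindered glycidic ester may be over-reduced or not reduced at −78 °C. The fallback sets out from 7 and comes back at 8. It passes through an amide whose reduction stops at the aldehyde stage by chelation. MeNH(OMe)·HCl with i-PrMgCl (THF, −20 → 0 °C) converts 7 into (1S,6R)-N-methoxy-N,2,2,6-tetramethyl-7-oxabicyclo[4.1.0]heptane-1-carboxamide F6. i-Bu2AlH (THF, −78 °C) then gives a stable chelated tetrahedral intermediate that releases 8 on work-up.

## Further compounds

F1 | step 3 | 2-chloro-3,3-dimethyl-7-oxooctanoic acid (racemic) | OC(=O)C(Cl)C(C)(C)CCCC(C)=O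
F2 | step 3 | 8-phenylmenthyl 2-chloro-3,3-dimethyl-7-oxooctanoate (both C2 epimers; hand of the auxiliary not drawn here or in F3) | CC(=O)CCCC(C)(C)C(Cl)C(=O)OC1CC(C)CCC1C(C)(C)c1ccccc1
F3 | step 3 | 8-phenylmenthyl (1S,6R)-2,2,6-trimethyl-7-oxabicyclo[4.1.0]heptane-1-carboxylate | O=C(OC1CC(C)CCC1C(C)(C)c1ccccc1)[C@@]12O[C@]1(C)CCCC2(C)C
F4 | step 3 | [(1R,6R)-2,2,6-trimethyl-7-oxabicyclo[4.1.0]heptan-1-yl]methanol | OC[C@@]12O[C@]1(C)CCCC2(C)C
F5 | step 2 | methyl 2-chloro-4-iodo-3,3-dimethyl-7-oxooctanoate (diastereomer mixture) | COC(=O)C(Cl)C(C)(C)C(I)CCC(C)=O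
F6 | step 4 | (1S,6R)-N-methoxy-N,2,2,6-tetramethyl-7-oxabicyclo[4.1.0]heptane-1-carboxamide | CON(C)C(=O)[C@@]12O[C@]1(C)CCCC2(C)C
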